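Count what one turn costs Q.

Q 0.20 M; Z 0.0200 M; time 20 min

    Q → G + D (k1 = 0.028 min⁻¹)
    Q + G ⇌ Q.G, settled at all times (K2 = 1100 M⁻¹)
    G ⇌ L + Z, settled at all times (K3 = 1.0 × 10⁻⁵ M)
    Q + Z → G + Z + D (k4 = 3.4 M⁻¹ min⁻¹)
    2 Q → Q2 (k5 = 0.089 M⁻¹ min⁻¹)

* part of the Q that has reacted at 20 min
* pH of the solution at 20 min

- Z is the free proton; pH is minus the decimal logarithm of its molar concentration
- percentages count the Q that a species holds: one Q2 counts as two
- G is meant together with its Q.G
- a step written with two of one species runs at k times the square of its concentration and takes two of it each time
- what has gone from Q into another species counts as reacted, even if it can come back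
- run time (flask): 20 min

Z returns at each turn of its step. Its other source is small: if the whole charge of Q stood as free G, the extra Z would reach 1.00 × 10⁻⁴ M, far less than the 0.0200 M charged. So the pH should stay where the charged Z puts it, and the proton route is pseudo-first-order in Q.

How fast does Q turn over? The two routes add up to 0.0960 min⁻¹, the proton route being the faster. But what becomes of each G released? Bound stands against free at 220 to one at the start, so nearly all of it takes a second Q. One turn then removes two Q, and Q should fall exponentially with the capture constant 0.192 min⁻¹, twice the summed constant of the two routes.

When does that stop? Bound G follows free Q down, so a falling Q also gets Q back from Q.G. With one D made for every two Q taken, D stands near 0.100 M, and the return matches the fall near a free Q of 0.00953 M, the square root of D over the binding constant; there control changes hands, and the constant of the fall drops to 0.0960 min⁻¹. The capture constant by itself puts Q at 0.00430 M by 20 min, below that crossing, which it reaches at 15.9 min. Dimerisation, at 0.0356 min⁻¹ per Q at the start, is slower and is set aside. Running the remaining 4.10 min at the lower constant gives 96.8 % reacted.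

The forecast is lower, at 96.1 % (from 95 % to 97 %), with a pH of 1.7, and it has free Q falling “with the tail slowed as Q.G releases Q back”.

The simulation gives 96.3 % reacted and a pH of 1.70, which is 0.20 percentage points above the forecast and 0.50 points below the reckoning. In this flask at 20.0 min, D holds 46.5 % of the Q charged and Q.G 41.4 %, or 0.890 Q.G per D. The capture constant leaves 14.7 % of Q at 10.0 min, where the flask holds 13.4 %, and 2.15 % at 20 min, where it holds 3.68 %.

For the flask left until 12 min, earlier than the crossing, the capture constant gives 90.0 % reacted. The simulation of that flask gives 90.5 %.

The constants are those of an exercise.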